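**Plan**

- Numbering of target 12 (bicyclo[3.2.1]oct-3-ene-2,8-dione): C1 prenyl bridgehead, C5 methyl bridgehead, C6 the CH that carries CMe2OH, C7 CH2, C8 bridging C=O. Retrosynthetic cuts: C5–C6 together with the tertiary C–O bond (last ring); the C3–acyl bond; C5–C8 and C3–C4 of the six-membered ring; C1–C7 and C1–CH2 of the two prenyl-derived arms.
- Forward: an open chain is built on one acetoacetate carbon (1 → 5), a dianion Claisen closure gives the six-membered trione 6, C-acylation gives 9, and the cyclopentanone C1–C8–C5–C6–C7 is closed last across the intact six-membered ring.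
- Enabling feature: in 9 the methyl-bearing enol carbon (future C5, between two ring carbonyls) and the gem-diprenyl carbon (future C1) are 1,3-related across the future C8 carbonyl, so a radical at the former reaches the CH end of a prenyl group by 5-exo attack. The two prenyl groups are diastereotopic.
- Activating group: a bromine atom placed on that enol carbon. The ring closure moves it to the side chain and the last step exchanges it for OH.
- Stereochemistry: the (2R) centre comes from acid 7. C1 and C5 are set together by the enzyme's choice of one prenyl group. C6 is exo through the shape of the 5-exo transition state.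

Key step: step 5

Assumption: enolisable β-polyketones are written as one tautomer each, and (2R)-2-methylbutanoic acid is taken as a purchasable reagent.

**Step 1**
Reactants: 1 methyl acetoacetate; 2 prenyl bromide (1-bromo-3-methylbut-2-ene)
Product: 3 methyl 2-acetyl-5-methyl-2-(3-methylbut-2-en-1-yl)hex-4-enoate
Conditions: NaH (2.2 equiv, two portions), 2 (2.2 equiv), THF, 0 → 50 °C
Reagents that add atoms: none
Why: Double C-alkylation of the acetoacetate enolate (acetoacetic ester alkylation) with a reactive allylic bromide should place both prenyl groups on the doubly activated carbon, and no stereocentre is formed.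

**Step 2**
Reactants: 3 methyl 2,2-diprenylacetoacetate; 4 propanoyl chloride
Product: 5 methyl 2,2-bis(3-methylbut-2-en-1-yl)-3,5-dioxoheptanoate
Conditions: MgBr2·OEt2 (2.5 equiv), iPr2NEt (3 equiv), CH2Cl2, 0 °C → rt
Reagents that add atoms: none
Why: Soft enolisation of the only enolisable position, the acetyl methyl group, within the magnesium chelate followed by C-acylation (crossed Claisen-type acylation of a ketone) should give the 1,3-diketone, whose magnesium chelate resists a second acylation, and no stereocentre is formed.

**Step 3**
Reactants: 5 diketo ester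
Product: 6 2-methyl-4,4-bis(3-methylbut-2-en-1-yl)cyclohexane-1,3,5-trione
Conditions: LiN(iPr)2 (3.2 equiv), THF, −78 → 0 °C; then aqueous HCl
Reagents that add atoms: none
Why: The 1,3-dianion of the β-diketone should attack the ester through its terminal carbanion in a 6-exo-trig Claisen (Dieckmann-type) condensation to close the six-membered trione, and the methyl-bearing carbon stays enolisable and needs no control.

**Step 4**
Reactants: 6 cyclic trione; 7 (2R)-2-methylbutanoic acid
Product: 9 3,5-dihydroxy-4-methyl-2-[(2R)-2-methylbutanoyl]-6,6-bis(3-methylbut-2-en-1-yl)cyclohexa-2,4-dien-1-one, via enol ester 8 (not isolated)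
Conditions: DCC (1.1 equiv), DMAP (1.2 equiv), CH2Cl2, 0 °C → rt, Ar
Reagents that add atoms: none
Why: Steglich esterification should give enol ester 8, and DMAP should then shift the acyl group from oxygen to carbon (the acyl migration known for cyclic 1,3-diones) at the only ring carbon that can end as an enolised triketone, while the (2R) centre is brought in unchanged with 7.

**Step 5**
Reactants: 9 enolised acyl trione
Product: 11 (1S,5S,6S)-6-(2-bromopropan-2-yl)-4-hydroxy-5-methyl-3-[(2R)-2-methylbutanoyl]-1-(3-methylbut-2-en-1-yl)bicyclo[3.2.1]oct-3-ene-2,8-dione, via bromotrione 10 (not isolated)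
Conditions: NBS (1.0 equiv), MeCN, −40 °C, Ar; then transfer into E. coli cells expressing an engineered cytochrome P450 atom-transfer radical cyclase (CYP102A1 haem-domain lineage, variant found by screening for the (1S,5S,6S) series), M9-N buffer pH 7.4, 5 vol% MeCN, anaerobic, rt
Reagents that add atoms: N-bromosuccinimide, O=C1CCC(=O)N1Br
Why: Proposed new method: NBS should brominate the only free enol carbon of 9 to give 10 (both C4 epimers lead to the same planar radical), and the ferrous haem of the cyclase should then take the bromine atom to leave a tertiary carbon radical flanked by two ring carbonyls, which adds to the CH end of one prenyl group on the 1,3-related quaternary carbon before the new tertiary side-chain radical takes bromine back from the ferric bromide haem. The closest known reaction type is the atom-transfer radical cyclisation of α-halo carbonyl compounds onto alkenes, known with CuCl/2,2′-bipyridine and, with control of absolute configuration, with evolved haem proteins on α-bromo amides, while oxidative radical cyclisations of dearomatised prenylated acylphloroglucinols show that this C–C bond closes readily in this substrate family. The cyclopentanone ring C1–C8–C5–C6–C7 closes in the 5-exo-trig mode across the six-membered ring and thereby makes the bicyclo[3.2.1]octane. C1 and C5 are set together by the choice of one of the two diastereotopic prenyl groups, which is the same as the choice of the face of the planar radical and is left to the chiral pocket of the enzyme, whereas C6 is set exo by the substrate because the dimethyl-substituted alkene end points away from the enone bridge in the transition state. The step needs selection between the prenyl groups (enzyme), 5-exo over 6-endo closure (attack at the less substituted alkene carbon gives a tertiary radical), C–C in place of C–O bond formation (radical and not enolate reactivity), reaction at the methyl-bearing and not at the acyl-bearing ring carbon (the bromine atom marks the site) and bromine return faster than attack on the second prenyl group (the return happens inside the pocket), and the oxygen-free medium leaves both alkenes otherwise untouched.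

**Step 6**
Reactants: 11 tertiary bromide
Product: 12 (1S,5S,6S)-4-hydroxy-6-(2-hydroxypropan-2-yl)-5-methyl-3-[(2R)-2-methylbutanoyl]-1-(3-methylbut-2-en-1-yl)bicyclo[3.2.1]oct-3-ene-2,8-dione
Conditions: Ag2CO3 (0.6 equiv), acetone/H2O 4:1, 0 °C → rt, dark
Reagents that add atoms: water, O
Why: Silver-assisted SN1 hydrolysis of the tertiary bromide should give the tertiary alcohol because the cationic carbon is exocyclic and not stereogenic, so that C1, C5, C6 and the side-chain centre are untouched.

**Compound list**

1 | methyl 3-oxobutanoate (methyl acetoacetate) | CC(=O)CC(=O)OC | starting material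
2 | 1-bromo-3-methylbut-2-ene (prenyl bromide) | CC(C)=CCBr | starting material
3 | methyl 2-acetyl-5-methyl-2-(3-methylbut-2-en-1-yl)hex-4-enoate | CC(=O)C(CC=C(C)C)(CC=C(C)C)C(=O)OC | intermediate
4 | propanoyl chloride | CCC(=O)Cl | starting material
5 | methyl 2,2-bis(3-methylbut-2-en-1-yl)-3,5-dioxoheptanoate | CCC(=O)CC(=O)C(CC=C(C)C)(CC=C(C)C)C(=O)OC | intermediate
6 | 2-methyl-4,4-bis(3-methylbut-2-en-1-yl)cyclohexane-1,3,5-trione (enolised, C2 not configurationally stable) | CC1C(=O)CC(=O)C(CC=C(C)C)(CC=C(C)C)C1=O | intermediate
7 | (2R)-2-methylbutanoic acid | CC[C@@H](C)C(=O)O | starting material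
8 | 6-methyl-4,4-bis(3-methylbut-2-en-1-yl)-3,5-dioxocyclohex-1-en-1-yl (2R)-2-methylbutanoate (one of the regioisomeric enol esters) | CC[C@@H](C)C(=O)OC1=CC(=O)C(CC=C(C)C)(CC=C(C)C)C(=O)C1C | intermediate
9 | 3,5-dihydroxy-4-methyl-2-[(2R)-2-methylbutanoyl]-6,6-bis(3-methylbut-2-en-1-yl)cyclohexa-2,4-dien-1-one | CC[C@@H](C)C(=O)C1=C(O)C(C)=C(O)C(CC=C(C)C)(CC=C(C)C)C1=O | intermediate
10 | 4-bromo-3-hydroxy-4-methyl-2-[(2R)-2-methylbutanoyl]-6,6-bis(3-methylbut-2-en-1-yl)cyclohex-2-ene-1,5-dione (both C4 epimers) | CC[C@@H](C)C(=O)C1=C(O)C(C)(Br)C(=O)C(CC=C(C)C)(CC=C(C)C)C1=O | intermediate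
11 | (1S,5S,6S)-6-(2-bromopropan-2-yl)-4-hydroxy-5-methyl-3-[(2R)-2-methylbutanoyl]-1-(3-methylbut-2-en-1-yl)bicyclo[3.2.1]oct-3-ene-2,8-dione | CC[C@@H](C)C(=O)C1=C(O)[C@@]2(C)C(=O)[C@](CC=C(C)C)(C[C@@H]2C(C)(C)Br)C1=O | intermediate
12 | (1S,5S,6S)-4-hydroxy-6-(2-hydroxypropan-2-yl)-5-methyl-3-[(2R)-2-methylbutanoyl]-1-(3-methylbut-2-en-1-yl)bicyclo[3.2.1]oct-3-ene-2,8-dione | CC[C@@H](C)C(=O)C1=C(O)[C@@]2(C)C(=O)[C@](CC=C(C)C)(C[C@@H]2C(C)(C)O)C1=O | target

Total step count: 6. Longest linear sequence: 6 steps (1 → 3 → 5 → 6 → 9 → 11 → 12).

**Steps most likely to fail**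

1. Step 5 (Proposed new method). What may go wrong:
   - reductive loss of bromine from 10 back to 9 by thiols of the cell preparation;
   - bromonium-type or free-radical cyclisation outside the active site, with no choice between the two prenyl groups;
   - alkylation of the protein by the electrophilic bromide.

   The fallback uses known chemistry, sets out from 9 and comes back at 12, by-passing 10 and 11. It is an aerobic manganese triacetate-mediated oxidative radical cyclisation: Mn(OAc)3·2H2O (0.2 equiv), O2 (1 atm), AcOH/EtOH, rt. The enol radical should close the same 5-exo ring, and O2 should trap the tertiary radical. This gives tertiary hydroperoxide F1 together with the hydroperoxide of opposite ring configuration F2. Reduction of the mixture with PPh3 (CH2Cl2, 0 °C) should give 12 and the (1R,5R,6R) alcohol F3. These two are diastereomers because of the (2R) side chain and are separated by preparative HPLC. The ring configuration is then sorted and no longer controlled.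

2. Step 6. What may go wrong: loss of a proton from the tertiary cation, or capture of the cation by the remaining prenyl double bond in place of water.

   The fallback sets out from 11 and comes back at 12. A deliberate E2 elimination toward a methyl group with DBU (toluene, 60 °C) should give isopropenyl compound F4. A Mukaiyama hydration (Co(acac)2 cat., PhSiH3, O2, iPrOH, rt) should then add water in the Markovnikov sense to the 1,1-disubstituted alkene, which takes up a hydrogen atom faster than the trisubstituted prenyl alkene. No cation is formed and C6 is not touched.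

3. Step 4. What may go wrong: incomplete O-to-C acyl migration at the hindered ring position, or partial loss of configuration at the α-carbon of the acyl group through enolisation of the acylpyridinium ion.

   The fallback sets out from 7 and 6 and comes back at 9. Acid 7 is converted with 1H-benzotriazole and SOCl2 (CH2Cl2, rt) into N-acylbenzotriazole F5, a neutral acyl donor. F5 should C-acylate the magnesium chelate of 6 directly under soft enolisation (MgBr2·OEt2, iPr2NEt, CH2Cl2), so that neither an enol ester nor an acylpyridinium ion is involved.

Further compounds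
F1 | step 5 | (1S,5S,6S)-6-(2-hydroperoxypropan-2-yl)-4-hydroxy-5-methyl-3-[(2R)-2-methylbutanoyl]-1-(3-methylbut-2-en-1-yl)bicyclo[3.2.1]oct-3-ene-2,8-dione | CC[C@@H](C)C(=O)C1=C(O)[C@@]2(C)C(=O)[C@](CC=C(C)C)(C[C@@H]2C(C)(C)OO)C1=O
F2 | step 5 | (1R,5R,6R)-6-(2-hydroperoxypropan-2-yl)-4-hydroxy-5-methyl-3-[(2R)-2-methylbutanoyl]-1-(3-methylbut-2-en-1-yl)bicyclo[3.2.1]oct-3-ene-2,8-dione | CC[C@@H](C)C(=O)C1=C(O)[C@]2(C)C(=O)[C@@](CC=C(C)C)(C[C@H]2C(C)(C)OO)C1=O
F3 | step 5 | (1R,5R,6R)-4-hydroxy-6-(2-hydroxypropan-2-yl)-5-methyl-3-[(2R)-2-methylbutanoyl]-1-(3-methylbut-2-en-1-yl)bicyclo[3.2.1]oct-3-ene-2,8-dione | CC[C@@H](C)C(=O)C1=C(O)[C@]2(C)C(=O)[C@@](CC=C(C)C)(C[C@H]2C(C)(C)O)C1=O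
F4 | step 6 | (1S,5S,6R)-4-hydroxy-5-methyl-3-[(2R)-2-methylbutanoyl]-1-(3-methylbut-2-en-1-yl)-6-(prop-1-en-2-yl)bicyclo[3.2.1]oct-3-ene-2,8-dione | CC[C@@H](C)C(=O)C1=C(O)[C@@]2(C)C(=O)[C@](CC=C(C)C)(C[C@@H]2C(C)=C)C1=O
F5 | step 4 | (2R)-1-(1H-benzotriazol-1-yl)-2-methylbutan-1-one | CC[C@@H](C)C(=O)n1nnc2ccccc12
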